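**Retrosynthetic overview**
1. Target 7 ⇐ macrocycle 6 by fluoride release of a temporary 4'‑O–Si(iPr)2–O–Si(iPr)2–O‑4'' bridge, in the same flask.
2. 6 ⇐ tethered bis‑chalcone 5 by an intramolecular, catalyst‑controlled triplet [2+2] (C3–C4 bond first, then C1–C2). The cyclobutane and the 17‑membered bridge ring form in the same photochemical operation, and all four stereocentres are set there.
3. 5 ⇐ 2 × chalcone 3 + TIPDSCl2 4 by 4'‑OH‑selective bis‑silylation.
4. 3 ⇐ 2,4‑dihydroxyacetophenone 1 + benzaldehyde 2 by Claisen–Schmidt condensation. All benzene rings are bought.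

The Sc(III)·t‑Bu‑PyBox complex has to leave the Cβ Si face of the chelated chalcone open; the two ligand enantiomers are equally available, and the sense of induction is assigned from the first run.

Target configuration: (1R,2R,3S,4S), with every substituent trans to both ring neighbours (C2‑symmetric).

**Step 1**
Reactants: 1 2,4‑dihydroxyacetophenone; 2 benzaldehyde (1.2 equiv)
Product: 3 (E)‑1‑(2,4‑dihydroxyphenyl)‑3‑phenylprop‑2‑en‑1‑one (2',4'‑dihydroxychalcone)
Conditions: KOH (50% aq., 10 equiv), EtOH, 0 °C → rt, 48 h; then 2 M HCl to pH 3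
Reagents that add atoms: none
Why: Claisen–Schmidt (crossed aldol) condensation of the methyl ketone enolate with the non‑enolisable aldehyde, followed by E1cB dehydration that gives only the conjugated E‑alkene.

**Step 2**
Reactants: 3 (E)‑2',4'‑dihydroxychalcone (2.1 equiv); 4 1,3‑dichloro‑1,1,3,3‑tetraisopropyldisiloxane (1.0 equiv)
Product: 5 1,3‑bis{3‑hydroxy‑4‑[(2E)‑3‑phenylprop‑2‑enoyl]phenoxy}‑1,1,3,3‑tetraisopropyldisiloxane (two molecules of 3 joined through their 4'‑oxygens; both 2'‑OH free; both alkenes E)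
Conditions: imidazole (4.5 equiv), DMF, 0 °C → rt, 4 h, amber glassware
Reagents that add atoms: 1,3‑dichloro‑1,1,3,3‑tetraisopropyldisiloxane (4), CC(C)[Si](Cl)(C(C)C)O[Si](Cl)(C(C)C)C(C)C
Why: Imidazole‑promoted O‑silylation is selective for the acidic, unhindered 4'‑OH because the 2'‑OH is locked in a hydrogen bond to the carbonyl, and each Si–Cl end of the disiloxane captures one chalcone; no stereocentre is formed.

**Step 3**
Reactants: 5 disiloxane‑tethered bis‑chalcone
Product: 7 [(1R,2R,3S,4S)‑3,4‑diphenylcyclobutane‑1,2‑diyl]bis[(2,4‑dihydroxyphenyl)methanone] (CNP0118806.1), via disiloxane‑bridged macrocycle 6 (not isolated)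
Conditions: Sc(OTf)3 (10 mol%), t‑Bu‑PyBox (15 mol%, enantiomer giving the (1R,2R,3S,4S) product), Ru(bpy)3(PF6)2 (2.5 mol%), i‑PrOAc/MeCN 3:1 (5 mM), degassed, blue LEDs (455 nm), rt, 24 h; then TBAF (2.5 equiv), AcOH (2.5 equiv), THF, 0 °C, 30 min
Reagents that add atoms: none
Why: Proposed new method: the closest known reaction is the chiral Sc(III)–PyBox Lewis‑acid‑catalysed, Ru(bpy)3‑sensitised triplet [2+2] photocycloaddition of 2'‑hydroxychalcones with styrenes and dienes, and here the 2π partner is the second chalcone held by the disiloxane bridge, so only the Sc‑chelated enone (triplet energy lowered below that of excited Ru(bpy)3) is sensitised, its Cβ bonds on the catalyst‑open Si face to Cβ of the tethered chalcone with like topicity (phenyls anti) to set C3 and C4 as S,S, and the resulting bis(α‑acyl) triplet 1,4‑diradical closes C1–C2 with every substituent trans to its neighbours (R,R, which is also the thermodynamic arrangement at these epimerisable centres), so that the cyclobutane and the 17‑membered ring form together before buffered fluoride cleaves the two aryl silyl ethers without touching the ketones or the stereocentres.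

**Compound list**
1 | 1‑(2,4‑dihydroxyphenyl)ethan‑1‑one (2,4‑dihydroxyacetophenone) | CC(=O)c1ccc(O)cc1O | starting material
2 | benzaldehyde | O=Cc1ccccc1 | starting material
3 | (E)‑1‑(2,4‑dihydroxyphenyl)‑3‑phenylprop‑2‑en‑1‑one | O=C(/C=C/c1ccccc1)c1ccc(O)cc1O | intermediate
4 | 1,3‑dichloro‑1,1,3,3‑tetraisopropyldisiloxane (TIPDSCl2) | CC(C)[Si](Cl)(C(C)C)O[Si](Cl)(C(C)C)C(C)C | starting material
5 | 1,3‑bis{3‑hydroxy‑4‑[(2E)‑3‑phenylprop‑2‑enoyl]phenoxy}‑1,1,3,3‑tetraisopropyldisiloxane | O=C(/C=C/c1ccccc1)c1ccc(O[Si](C(C)C)(C(C)C)O[Si](C(C)C)(C(C)C)Oc2ccc(C(=O)/C=C/c3ccccc3)c(O)c2)cc1O | intermediate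
6 | 4',4''‑O,O'‑(1,1,3,3‑tetraisopropyldisiloxane‑1,3‑diyl)‑bridged 7 (17‑membered ring; cyclobutane 1R,2R,3S,4S, all‑trans) | O=C(c1ccc(O[Si](C(C)C)(C(C)C)O[Si](C(C)C)(C(C)C)O5)cc1O)[C@H]1[C@H](C(=O)c2ccc5cc2O)[C@@H](c2ccccc2)[C@@H]1c1ccccc1 | intermediate (not isolated)
7 | [(1R,2R,3S,4S)‑3,4‑diphenylcyclobutane‑1,2‑diyl]bis[(2,4‑dihydroxyphenyl)methanone] | O=C(c1ccc(O)cc1O)[C@H]1[C@H](C(=O)c2ccc(O)cc2O)[C@@H](c2ccccc2)[C@@H]1c1ccccc1 | target

**Total step count:** 3
**Longest linear sequence:** 3 (1 → 3 → 5 → 7)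

**Steps most likely to fail, in order of risk**

Step 3 is the main risk. The partner arm must sit next to the Sc–PyBox centre, which may erode the ee; the cis‑diphenyl diastereomer may form; and the Lewis acid may attack the silyl ether. The fallback replaces catalyst control by auxiliary control; it sets out from 3 and comes back at 7. Two molecules of 3 are esterified at O‑4' with trans‑cyclohexane‑1,2‑dicarboxylic acid (whichever enantiomer leads to the 1R,2R,3S,4S cyclobutane; DCC, DMAP, CH2Cl2) to give bis{3‑hydroxy‑4‑[(2E)‑3‑phenylprop‑2‑enoyl]phenyl} trans‑cyclohexane‑1,2‑dicarboxylate F1. Sensitised irradiation without chiral ligand (Sc(OTf)3, Ru(bpy)3(PF6)2, blue LEDs, 5 mM) closes it to the 18‑membered 4',4''‑O,O'‑(trans‑cyclohexane‑1,2‑dicarbonyl)‑bridged 7 F2. The two cyclobutane antipodes on the same tether are diastereomers and are separated on silica or by crystallisation. Methanolysis of the aryl esters (Et3N, MeOH, rt) then rejoins the route at 7.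

Step 2 is next: the aryl disiloxane may hydrolyse on silica or not survive Sc(OTf)3. The fallback replaces the silicon linker by a carboxylate linker released by transesterification; it sets out from 3 and comes back at 7. Compound 3 is bis‑acylated at O‑4' with glutaryl dichloride (pyridine, CH2Cl2, 0 °C) to give bis{3‑hydroxy‑4‑[(2E)‑3‑phenylprop‑2‑enoyl]phenyl} pentanedioate F3. This goes through the photocycloaddition of step 3 to the 19‑membered 4',4''‑O,O'‑pentanedioyl‑bridged 7 F4, which is opened with Et3N/MeOH to reach 7.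

Step 1 is the least risky, but the doubly deprotonated ketone enolises sluggishly and Cannizzaro or flavanone side reactions can lower the yield. The fallback runs the condensation on a mono‑protected ketone; it sets out from 1 and comes back at 3. Compound 1 is alkylated selectively at O‑4 (MOMCl, i‑Pr2NEt, CH2Cl2, 0 °C) to give 1‑[2‑hydroxy‑4‑(methoxymethoxy)phenyl]ethan‑1‑one F5. Claisen–Schmidt condensation with 2 (KOH, EtOH, rt) gives (E)‑1‑[2‑hydroxy‑4‑(methoxymethoxy)phenyl]‑3‑phenylprop‑2‑en‑1‑one F6, and acidic methanolysis (3 M HCl, MeOH, 50 °C) returns 3.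

**Further compounds**
F1 | step 3 | bis{3‑hydroxy‑4‑[(2E)‑3‑phenylprop‑2‑enoyl]phenyl} trans‑cyclohexane‑1,2‑dicarboxylate (one enantiomer; tether stereocentres left unspecified in the SMILES of F1 and F2) | O=C(/C=C/c1ccccc1)c1ccc(OC(=O)C2CCCCC2C(=O)Oc2ccc(C(=O)/C=C/c3ccccc3)c(O)c2)cc1O
F2 | step 3 | 4',4''‑O,O'‑(trans‑cyclohexane‑1,2‑dicarbonyl)‑bridged 7 (18‑membered ring; cyclobutane 1R,2R,3S,4S) | O=C(c1ccc(OC(=O)C3CCCCC3C(=O)O5)cc1O)[C@H]1[C@H](C(=O)c2ccc5cc2O)[C@@H](c2ccccc2)[C@@H]1c1ccccc1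
F3 | step 2 | bis{3‑hydroxy‑4‑[(2E)‑3‑phenylprop‑2‑enoyl]phenyl} pentanedioate | O=C(/C=C/c1ccccc1)c1ccc(OC(=O)CCCC(=O)Oc2ccc(C(=O)/C=C/c3ccccc3)c(O)c2)cc1O
F4 | step 2 | 4',4''‑O,O'‑pentanedioyl‑bridged 7 (19‑membered ring; cyclobutane 1R,2R,3S,4S) | O=C(c1ccc(OC(=O)CCCC(=O)O5)cc1O)[C@H]1[C@H](C(=O)c2ccc5cc2O)[C@@H](c2ccccc2)[C@@H]1c1ccccc1
F5 | step 1 | 1‑[2‑hydroxy‑4‑(methoxymethoxy)phenyl]ethan‑1‑one | CC(=O)c1ccc(OCOC)cc1O
F6 | step 1 | (E)‑1‑[2‑hydroxy‑4‑(methoxymethoxy)phenyl]‑3‑phenylprop‑2‑en‑1‑one | O=C(/C=C/c1ccccc1)c1ccc(OCOC)cc1O
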